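**Retrosynthetic overview**

- Gnetucleistol F 33 ⇐ global desilylation of stilbene 32 ⇐ Horner–Wadsworth–Emmons coupling of C5 aldehyde 25 with phosphonate 30; the C7–OMe group comes from a C7–boron bond (B → OH → OMe).
- The strategy rests on ring A (C3a, C4, C5, C6, C7, C7a) carrying O1 on C7a and the stereogenic C3 on the neighbouring C3a. The chain O1–C2–C3 therefore ties two alkynes into a 1,6-diyne, and a third alkyne supplies C5 and C6. One Ru-catalysed (2+2+2) cyclotrimerisation forms C3a–C7a, C4–C5 and C6–C7, so ring A and the dihydrofuran ring are formed together; the two outer arenes are bought.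
- Diyne 20 ⇐ anti homopropargylic alcohol 12 by O-dichlorovinylation, elimination to the lithium alkynyl ether and borylation at that terminus only.
- 12 (both stereocentres) ⇐ aldehyde 2 + chiral allenylzinc from propargylic mesylate 10; 10 ⇐ ynone 8 by asymmetric transfer hydrogenation.

Key step: step 11

**Remarks on the chemistry (assumptions)**

- Boron on the ynol ether is carried as its naphthalene-1,8-diamine amide (Bdan = 2,3-dihydro-1H-naphtho[1,8-de][1,3,2]diazaborinin-2-yl), not as a pinacol ester. n-BuLi would lithiate a free terminal alkyne along with the ynol ether, so the second alkyne is kept silylated until boron is in place, and an alkynyl pinacol boronate would not survive the carbonate/methanol that then frees it.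
- TIPS (triisopropylsilyl) is used on the syringyl oxygen and on the primary oxygen: it resists migration to the neighbouring alkoxide under KH and survives aqueous acid. TBS = tert-butyldimethylsilyl.
- Benzylic alkynyl ethers rearrange on heating, so compounds 16–20 are handled at or below room temperature and purified on base-washed silica.
- Benzofuran numbering is used for the core (O1, C2, C3, C3a, C4–C7, C7a).

**Route**

Step 1
Reactants: 1 syringaldehyde
Product: 2 3,5-dimethoxy-4-(triisopropylsilyloxy)benzaldehyde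
Conditions: TIPSCl, imidazole, DMF, rt
Reagents that add atoms: triisopropylsilyl chloride, CC(C)[Si](Cl)(C(C)C)C(C)C
Why: Silyl ether formation at the phenol with imidazole as base and silyl-transfer agent; the aldehyde is untouched.

Step 2
Reactants: 3 ethyl glycolate
Product: 4 ethyl 2-(triisopropylsilyloxy)acetate
Conditions: TIPSCl, imidazole, DMF, rt
Reagents that add atoms: triisopropylsilyl chloride, CC(C)[Si](Cl)(C(C)C)C(C)C
Why: Silyl ether formation at an unhindered primary alcohol.

Step 3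
Reactants: 4 ethyl 2-(triisopropylsilyloxy)acetate
Product: 5 N-methoxy-N-methyl-2-(triisopropylsilyloxy)acetamide
Conditions: MeNH(OMe)·HCl, i-PrMgCl, THF, −20 → 0 °C
Reagents that add atoms: N,O-dimethylhydroxylamine hydrochloride, CNOC.Cl
Why: Weinreb amide formation by aminolysis of the ester with the magnesium amide made in the flask.

Step 4
Reactants: 5 N-methoxy-N-methyl-2-(triisopropylsilyloxy)acetamide; 6 ethynyltrimethylsilane
Product: 8 1-(triisopropylsilyloxy)-4-(trimethylsilyl)but-3-yn-2-one, via lithium (trimethylsilyl)acetylide 7 (not isolated)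
Conditions: 6, n-BuLi, THF, −78 °C; then 5, −78 → 0 °C; aq. NH4Cl
Reagents that add atoms: none
Why: Weinreb ketone synthesis; the chelated tetrahedral adduct holds until work-up, so the acetylide adds only once.

Step 5
Reactants: 8 1-(triisopropylsilyloxy)-4-(trimethylsilyl)but-3-yn-2-one
Product: 9 (2R)-1-(triisopropylsilyloxy)-4-(trimethylsilyl)but-3-yn-2-ol
Conditions: Ru[(S,S)-TsDPEN](p-cymene) (2 mol %), i-PrOH, rt
Reagents that add atoms: none
Why: Noyori–Ikariya asymmetric transfer hydrogenation of an ynone; hydride and proton are delivered to one carbonyl face in the six-membered Ru–H/N–H transition state, with the alkynyl group in the place an aryl group normally takes, which is expected to give the R alcohol with the (S,S) ligand (R here because CH2OSi outranks the alkynyl carbon).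

Step 6
Reactants: 9 (2R)-1-(triisopropylsilyloxy)-4-(trimethylsilyl)but-3-yn-2-ol
Product: 10 (2R)-1-(triisopropylsilyloxy)-4-(trimethylsilyl)but-3-yn-2-yl methanesulfonate
Conditions: MsCl, Et3N, CH2Cl2, −78 → 0 °C
Reagents that add atoms: methanesulfonyl chloride, CS(=O)(=O)Cl
Why: O-Sulfonylation; no bond to the stereocentre is broken, so the configuration is kept.

Step 7
Reactants: 10 (2R)-1-(triisopropylsilyloxy)-4-(trimethylsilyl)but-3-yn-2-yl methanesulfonate; 2 3,5-dimethoxy-4-(triisopropylsilyloxy)benzaldehyde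
Product: 12 (1R,2S)-1-[3,5-dimethoxy-4-(triisopropylsilyloxy)phenyl]-2-[(triisopropylsilyloxy)methyl]-4-(trimethylsilyl)but-3-yn-1-ol, via allenylzinc mesylate 11 (not isolated)
Conditions: Pd(OAc)2 (5 mol %), PPh3 (5 mol %), Et2Zn (3 equiv), THF, −78 → −20 °C
Reagents that add atoms: none
Why: Marshall propargylation: zerovalent palladium displaces the mesylate in an anti SN2' sense and transmetallation gives the configurationally defined allenylzinc 11, which adds to 2 through a cyclic SE2' transition state; the axis of 11 fixes the future C3 as S (net inversion at the mesylate carbon) and the cyclic transition state, with the aryl group turned away from the silyloxymethyl group, should set the future C2 as R (anti).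

Step 8
Reactants: 12 the anti alcohol of step 7; 13 trichloroethylene
Product: 16 (E)-1,2-dichlorovinyl ether of 12 [(1R,2S)-1-aryl-1-{[(E)-1,2-dichloroethenyl]oxy} derivative], via potassium alkoxide 14 (not isolated), via dichloroacetylene 15 (not isolated)
Conditions: KH, THF, 0 °C; then 13, −50 °C → rt
Reagents that add atoms: none
Why: Greene O-dichlorovinylation: the alkoxide dehydrochlorinates trichloroethylene and adds anti to the dichloroacetylene so formed; only the O–H bond changes, so both stereocentres are retained, and the bulky TIPS group on the neighbouring oxygen should not migrate to the alkoxide.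

Step 9
Reactants: 16 the dichlorovinyl ether of step 8
Product: 19 2-{[(1R,2S)-1-[3,5-dimethoxy-4-(triisopropylsilyloxy)phenyl]-2-[(triisopropylsilyloxy)methyl]-4-(trimethylsilyl)but-3-yn-1-yl]oxyethynyl}-2,3-dihydro-1H-naphtho[1,8-de][1,3,2]diazaborinine, via lithium alkynyl ether 17 (not isolated), via diisopropyl alkynylboronate 18 (not isolated)
Conditions: n-BuLi (2.2 equiv), THF, −78 → −40 °C; B(Oi-Pr)3, −78 °C; Me3SiCl, −78 → 0 °C; naphthalene-1,8-diamine, 0 °C → rt
Reagents that add atoms: triisopropyl borate, CC(C)OB(OC(C)C)OC(C)C; naphthalene-1,8-diamine, Nc1cccc2cccc(N)c12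
Why: Greene elimination and lithium–chlorine exchange give the lithium alkynyl ether, which is borylated like any acetylide (borate formation, release of the ester with Me3SiCl) and then transaminated by the chelating diamine to the base-stable Bdan group; the other alkyne is silylated and cannot be lithiated, so boron goes only to the ynol ether terminus.

Step 10
Reactants: 19 the silylated Bdan ynol ether of step 9
Product: 20 2-{[(1R,2S)-1-[3,5-dimethoxy-4-(triisopropylsilyloxy)phenyl]-2-[(triisopropylsilyloxy)methyl]but-3-yn-1-yl]oxyethynyl}-2,3-dihydro-1H-naphtho[1,8-de][1,3,2]diazaborinine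
Conditions: K2CO3 (0.3 equiv), MeOH/THF, 0 °C → rt
Reagents that add atoms: none
Why: Methanolysis of the alkynyl–SiMe3 bond; the Bdan group (boron made non-Lewis-acidic by the nitrogen lone pairs), the ynol ether and the hindered TIPS ethers tolerate carbonate in methanol.

Step 11
Reactants: 20 the diyne of step 10; 21 3,3-diethoxyprop-1-yne
Product: 22 2-[(2R,3S)-5-(diethoxymethyl)-2-[3,5-dimethoxy-4-(triisopropylsilyloxy)phenyl]-3-[(triisopropylsilyloxy)methyl]-2,3-dihydro-1-benzofuran-7-yl]-2,3-dihydro-1H-naphtho[1,8-de][1,3,2]diazaborinine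
Conditions: Cp*RuCl(cod) (10 mol %), 21 (4 equiv), ClCH2CH2Cl, rt, 20 added over 6 h
Reagents that add atoms: none
Why: Cp*RuCl(cod) loses cod and binds the two tethered alkynes of 20, which couple oxidatively to a bicyclic ruthenacycle in which the C3a–C7a bond already exists; alkyne 21 then inserts at the unsubstituted carbon C4 (C4–C5) and reductive elimination forms C6–C7, releasing the arene and the catalyst. The closest known reactions are Cp*RuCl-catalysed (2+2+2) cross-cyclotrimerisations of heteroatom-tethered 1,6-diynes, including ynol ethers, ynamides and boryl-substituted termini, with terminal alkynes. The dihydrofuran ring closes by the oxidative cyclisation of the 1,6-diyne on ruthenium, and ring A closes by insertion of the third alkyne followed by reductive elimination, a formal (2+2+2) cycloaddition. No stereocentre is formed; C2 and C3 are sp3 spectators in the tether and are not disturbed under neutral conditions. The step needs the acetal carbon at C5 (meta to boron) and cross- over self-coupling: the bulky Bdan group on C7 should make 21 approach the ruthenacycle at C4 with its substituent turned away from boron, and slow addition of 20 into an excess of 21 keeps the diyne concentration low. Room temperature also spares the benzylic ynol ether, which rearranges on heating.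

Step 12
Reactants: 22 the cyclotrimerisation product of step 11
Product: 23 [(2R,3S)-2-[3,5-dimethoxy-4-(triisopropylsilyloxy)phenyl]-5-formyl-3-[(triisopropylsilyloxy)methyl]-2,3-dihydro-1-benzofuran-7-yl]boronic acid
Conditions: 2 M HCl (aq), THF, rt
Reagents that add atoms: water, O
Why: Acid hydrolysis cleaves the B–N bonds of the Bdan group and the diethyl acetal in one operation; the diamine leaves as its hydrochloride in the aqueous phase, which keeps it from condensing with the new aldehyde, and the TIPS ethers resist dilute acid.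

Step 13
Reactants: 23 the boronic acid of step 12
Product: 24 (2R,3S)-2-[3,5-dimethoxy-4-(triisopropylsilyloxy)phenyl]-7-hydroxy-3-[(triisopropylsilyloxy)methyl]-2,3-dihydro-1-benzofuran-5-carbaldehyde
Conditions: NaBO3·4H2O, THF/H2O, rt
Reagents that add atoms: sodium perborate (NaBO3), [Na+].[O-]OB=O
Why: Oxidation of an arylboronic acid to the phenol (aryl shift from boron to oxygen, ipso); the aldehyde is meta to the new hydroxyl and not prone to Dakin oxidation under these mild conditions.

Step 14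
Reactants: 24 the phenol of step 13
Product: 25 (2R,3S)-2-[3,5-dimethoxy-4-(triisopropylsilyloxy)phenyl]-7-methoxy-3-[(triisopropylsilyloxy)methyl]-2,3-dihydro-1-benzofuran-5-carbaldehyde
Conditions: MeI, K2CO3, acetone, rt
Reagents that add atoms: iodomethane, CI
Why: Williamson O-methylation of the only free phenol; the hindered aryl TIPS ether is stable to carbonate in acetone.

Step 15
Reactants: 26 methyl 3,5-dihydroxybenzoate
Product: 27 methyl 3,5-bis(tert-butyldimethylsilyloxy)benzoate
Conditions: TBSCl, imidazole, DMF, rt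
Reagents that add atoms: tert-butyldimethylsilyl chloride, CC(C)(C)[Si](C)(C)Cl
Why: Silyl ether formation at both phenols.

Step 16
Reactants: 27 methyl 3,5-bis(tert-butyldimethylsilyloxy)benzoate
Product: 28 [3,5-bis(tert-butyldimethylsilyloxy)phenyl]methanol
Conditions: i-Bu2AlH (2.5 equiv), CH2Cl2, −78 → 0 °C
Reagents that add atoms: none
Why: Hydride reduction of the ester to the benzylic alcohol; aryl silyl ethers tolerate i-Bu2AlH at low temperature.

Step 17
Reactants: 28 [3,5-bis(tert-butyldimethylsilyloxy)phenyl]methanol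
Product: 29 1-(bromomethyl)-3,5-bis(tert-butyldimethylsilyloxy)benzene
Conditions: CBr4, PPh3, CH2Cl2, 0 °C
Reagents that add atoms: tetrabromomethane, BrC(Br)(Br)Br
Why: Appel bromination of a primary benzylic alcohol under neutral conditions.

Step 18
Reactants: 29 1-(bromomethyl)-3,5-bis(tert-butyldimethylsilyloxy)benzene
Product: 30 diethyl [3,5-bis(tert-butyldimethylsilyloxy)benzyl]phosphonate
Conditions: P(OEt)3, neat, 130 °C
Reagents that add atoms: triethyl phosphite, CCOP(OCC)OCC
Why: Michaelis–Arbuzov reaction of a benzylic bromide.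

Step 19
Reactants: 25 the aldehyde of step 14; 30 the phosphonate of step 18
Product: 32 (2R,3S)-5-{(E)-2-[3,5-bis(tert-butyldimethylsilyloxy)phenyl]ethenyl}-2-[3,5-dimethoxy-4-(triisopropylsilyloxy)phenyl]-7-methoxy-3-[(triisopropylsilyloxy)methyl]-2,3-dihydro-1-benzofuran, via sodium phosphonate carbanion 31 (not isolated)
Conditions: 30, NaH, THF, 0 °C; then 25, 0 °C → rt
Reagents that add atoms: none
Why: Horner–Wadsworth–Emmons olefination of an aryl aldehyde with a benzylic phosphonate anion, which gives the E stilbene through reversible addition and syn elimination from the more stable oxaphosphetane; the aldehyde has no acidic α-hydrogen and the stereocentres are not touched.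

Step 20
Reactants: 32 the protected stilbene of step 19
Product: 33 Gnetucleistol F, (2R,3S)-5-[(E)-2-(3,5-dihydroxyphenyl)ethenyl]-2-(4-hydroxy-3,5-dimethoxyphenyl)-3-(hydroxymethyl)-7-methoxy-2,3-dihydro-1-benzofuran
Conditions: n-Bu4NF (5 equiv), AcOH (5 equiv), THF, 0 °C → rt
Reagents that add atoms: none
Why: Fluoride-mediated cleavage of the four silyl ethers (two aryl TBS, one aryl TIPS, one primary TIPS); the acetic acid buffer keeps the electron-rich phenols protonated and away from air oxidation.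

**Compound list**

1 | syringaldehyde (4-hydroxy-3,5-dimethoxybenzaldehyde) | COc1cc(C=O)cc(OC)c1O | starting material
2 | 3,5-dimethoxy-4-(triisopropylsilyloxy)benzaldehyde | COc1cc(C=O)cc(OC)c1O[Si](C(C)C)(C(C)C)C(C)C | intermediate
3 | ethyl glycolate | CCOC(=O)CO | starting material
4 | ethyl 2-(triisopropylsilyloxy)acetate | CCOC(=O)CO[Si](C(C)C)(C(C)C)C(C)C | intermediate
5 | N-methoxy-N-methyl-2-(triisopropylsilyloxy)acetamide | CON(C)C(=O)CO[Si](C(C)C)(C(C)C)C(C)C | intermediate
6 | ethynyltrimethylsilane | C#C[Si](C)(C)C | starting material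
7 | lithium (trimethylsilyl)acetylide | [Li]C#C[Si](C)(C)C | intermediate
8 | 1-(triisopropylsilyloxy)-4-(trimethylsilyl)but-3-yn-2-one | C[Si](C)(C)C#CC(=O)CO[Si](C(C)C)(C(C)C)C(C)C | intermediate
9 | (2R)-1-(triisopropylsilyloxy)-4-(trimethylsilyl)but-3-yn-2-ol | C[Si](C)(C)C#C[C@@H](O)CO[Si](C(C)C)(C(C)C)C(C)C | intermediate
10 | (2R)-1-(triisopropylsilyloxy)-4-(trimethylsilyl)but-3-yn-2-yl methanesulfonate | C[Si](C)(C)C#C[C@@H](OS(C)(=O)=O)CO[Si](C(C)C)(C(C)C)C(C)C | intermediate
11 | (aR)-[4-(triisopropylsilyloxy)-1-(trimethylsilyl)buta-1,2-dien-1-yl]zinc methanesulfonate | CS(=O)(=O)O[Zn]C([Si](C)(C)C)=[C@]=C([H])CO[Si](C(C)C)(C(C)C)C(C)C | intermediate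
12 | (1R,2S)-1-[3,5-dimethoxy-4-(triisopropylsilyloxy)phenyl]-2-[(triisopropylsilyloxy)methyl]-4-(trimethylsilyl)but-3-yn-1-ol | COc1cc([C@@H]([C@H](CO[Si](C(C)C)(C(C)C)C(C)C)C#C[Si](C)(C)C)O)cc(OC)c1O[Si](C(C)C)(C(C)C)C(C)C | intermediate
13 | trichloroethylene | ClC=C(Cl)Cl | starting material
14 | potassium alkoxide of 12 | COc1cc([C@@H]([C@H](CO[Si](C(C)C)(C(C)C)C(C)C)C#C[Si](C)(C)C)[O-])cc(OC)c1O[Si](C(C)C)(C(C)C)C(C)C.[K+] | intermediate
15 | dichloroacetylene | ClC#CCl | intermediate
16 | (E)-1,2-dichlorovinyl ether of 12, (1R,2S) | COc1cc([C@@H]([C@H](CO[Si](C(C)C)(C(C)C)C(C)C)C#C[Si](C)(C)C)O/C(Cl)=C\Cl)cc(OC)c1O[Si](C(C)C)(C(C)C)C(C)C | intermediate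
17 | lithium alkynyl ether of 12 (lithium 2-alkoxyacetylide), (1R,2S) | COc1cc([C@@H]([C@H](CO[Si](C(C)C)(C(C)C)C(C)C)C#C[Si](C)(C)C)OC#C[Li])cc(OC)c1O[Si](C(C)C)(C(C)C)C(C)C | intermediate
18 | diisopropyl (alkoxyethynyl)boronate of 12, (1R,2S) | COc1cc([C@@H]([C@H](CO[Si](C(C)C)(C(C)C)C(C)C)C#C[Si](C)(C)C)OC#CB(OC(C)C)OC(C)C)cc(OC)c1O[Si](C(C)C)(C(C)C)C(C)C | intermediate
19 | Bdan alkynyl ether with C-silylated second alkyne, (1R,2S) (product of step 9) | COc1cc([C@@H]([C@H](CO[Si](C(C)C)(C(C)C)C(C)C)C#C[Si](C)(C)C)OC#CB2Nc3cccc4cccc(N2)c34)cc(OC)c1O[Si](C(C)C)(C(C)C)C(C)C | intermediate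
20 | Bdan alkynyl ether diyne with free terminal alkyne, (1R,2S) (precursor of the key step) | COc1cc([C@@H]([C@H](CO[Si](C(C)C)(C(C)C)C(C)C)C#C)OC#CB2Nc3cccc4cccc(N2)c34)cc(OC)c1O[Si](C(C)C)(C(C)C)C(C)C | intermediate
21 | 3,3-diethoxyprop-1-yne | C#CC(OCC)OCC | starting material
22 | trans-(2R,3S)-7-Bdan-5-(diethoxymethyl)-2-[3,5-dimethoxy-4-(triisopropylsilyloxy)phenyl]-3-[(triisopropylsilyloxy)methyl]-2,3-dihydrobenzofuran (product of the key step) | COc1cc([C@@H]2Oc3c(B4Nc5cccc6cccc(N4)c56)cc(C(OCC)OCC)cc3[C@H]2CO[Si](C(C)C)(C(C)C)C(C)C)cc(OC)c1O[Si](C(C)C)(C(C)C)C(C)C | intermediate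
23 | [(2R,3S)-2-[3,5-dimethoxy-4-(triisopropylsilyloxy)phenyl]-5-formyl-3-[(triisopropylsilyloxy)methyl]-2,3-dihydro-1-benzofuran-7-yl]boronic acid | COc1cc([C@@H]2Oc3c(B(O)O)cc(C=O)cc3[C@H]2CO[Si](C(C)C)(C(C)C)C(C)C)cc(OC)c1O[Si](C(C)C)(C(C)C)C(C)C | intermediate
24 | (2R,3S)-2-[3,5-dimethoxy-4-(triisopropylsilyloxy)phenyl]-7-hydroxy-3-[(triisopropylsilyloxy)methyl]-2,3-dihydro-1-benzofuran-5-carbaldehyde | COc1cc([C@@H]2Oc3c(O)cc(C=O)cc3[C@H]2CO[Si](C(C)C)(C(C)C)C(C)C)cc(OC)c1O[Si](C(C)C)(C(C)C)C(C)C | intermediate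
25 | (2R,3S)-2-[3,5-dimethoxy-4-(triisopropylsilyloxy)phenyl]-7-methoxy-3-[(triisopropylsilyloxy)methyl]-2,3-dihydro-1-benzofuran-5-carbaldehyde | COc1cc([C@@H]2Oc3c(OC)cc(C=O)cc3[C@H]2CO[Si](C(C)C)(C(C)C)C(C)C)cc(OC)c1O[Si](C(C)C)(C(C)C)C(C)C | intermediate
26 | methyl 3,5-dihydroxybenzoate | COC(=O)c1cc(O)cc(O)c1 | starting material
27 | methyl 3,5-bis(tert-butyldimethylsilyloxy)benzoate | COC(=O)c1cc(O[Si](C)(C)C(C)(C)C)cc(O[Si](C)(C)C(C)(C)C)c1 | intermediate
28 | [3,5-bis(tert-butyldimethylsilyloxy)phenyl]methanol | OCc1cc(O[Si](C)(C)C(C)(C)C)cc(O[Si](C)(C)C(C)(C)C)c1 | intermediate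
29 | 1-(bromomethyl)-3,5-bis(tert-butyldimethylsilyloxy)benzene | BrCc1cc(O[Si](C)(C)C(C)(C)C)cc(O[Si](C)(C)C(C)(C)C)c1 | intermediate
30 | diethyl [3,5-bis(tert-butyldimethylsilyloxy)benzyl]phosphonate | CCOP(=O)(Cc1cc(O[Si](C)(C)C(C)(C)C)cc(O[Si](C)(C)C(C)(C)C)c1)OCC | intermediate
31 | sodium salt of the benzylic carbanion of 30 | CCOP(=O)([CH-]c1cc(O[Si](C)(C)C(C)(C)C)cc(O[Si](C)(C)C(C)(C)C)c1)OCC.[Na+] | intermediate
32 | (2R,3S)-5-{(E)-2-[3,5-bis(tert-butyldimethylsilyloxy)phenyl]ethenyl}-2-[3,5-dimethoxy-4-(triisopropylsilyloxy)phenyl]-7-methoxy-3-[(triisopropylsilyloxy)methyl]-2,3-dihydro-1-benzofuran | COc1cc([C@@H]2Oc3c(OC)cc(/C=C/c4cc(O[Si](C)(C)C(C)(C)C)cc(O[Si](C)(C)C(C)(C)C)c4)cc3[C@H]2CO[Si](C(C)C)(C(C)C)C(C)C)cc(OC)c1O[Si](C(C)C)(C(C)C)C(C)C | intermediate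
33 | Gnetucleistol F | COc1cc([C@@H]2Oc3c(OC)cc(/C=C/c4cc(O)cc(O)c4)cc3[C@H]2CO)cc(OC)c1O | target

**Step count**

Total: 20 steps. Longest linear sequence: 15 steps (steps 2–14, 19, 20).

**Steps most likely to fail**

1. Step 11. Alkyne 21 may insert with the reverse orientation (acetal carbon ending at C6), the diyne may couple with itself faster than it captures 21, or the bulky boron-bearing ynol ether terminus may not enter the ruthenacycle at all.
 Fallback: ring A is taken from a bought arene and the dihydrofuran ring is closed by a rhodium carbene C–H insertion. The fallback sets out from 2 and comes back at 25.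
 - NaBH4 in MeOH reduces 2 to [3,5-dimethoxy-4-(triisopropylsilyloxy)phenyl]methanol F1.
 - Mitsunobu etherification (PPh3, DIAD) with commercial 5-bromovanillin (COc1cc(C=O)cc(Br)c1O) gives 3-bromo-4-{[3,5-dimethoxy-4-(triisopropylsilyloxy)phenyl]methoxy}-5-methoxybenzaldehyde F2; its ring already has the C7 methoxy group and the C5 aldehyde.
 - MeOH, HC(OMe)3 and PPTS give the dimethyl acetal F3.
 - Palladium-catalysed α-arylation with BrZnCH2CO2t-Bu (Pd(dba)2, Q-Phos, THF) gives the tert-butyl arylacetate F4.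
 - Diazo transfer (p-acetamidobenzenesulfonyl azide, DBU) gives the tert-butyl aryldiazoacetate F5.
 - Rh2(S-PTTL)4 or its enantiomer, whichever delivers 2R, effects 1,5-insertion of the carbene into the benzylic ether C–H bond and gives the cis-(2R,3S) dihydrobenzofuran ester F6.
 - DBU epimerises C3 to the more stable trans-(2R,3R) ester F7.
 - LiAlH4 gives the trans-(2R,3S) primary alcohol F8.
 - TIPSOTf and 2,6-lutidine give the TIPS ether acetal F9, and PPTS in wet acetone frees the aldehyde to give 25.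

2. Step 9. The alkynyl–boron bond may be protonolysed, or the amine and the liberated alcohol may add across the electron-rich ynol ether, while the alkoxy groups on boron are exchanged for the diamine; the lithium–chlorine exchange may also stay incomplete.
 Fallback: chlorine replaces boron as the handle on the ynol ether terminus, which also removes the need to protect the second alkyne. The fallback sets out from 16 and comes back at 24.
 - K2CO3 in MeOH removes the alkynyl silyl group and gives the terminal-alkyne dichlorovinyl ether F10.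
 - LiN(i-Pr)2 (2.2 equiv, THF, −78 °C, then NH4Cl) eliminates HCl without halogen–lithium exchange, the free alkyne being simply reprotonated, and gives the chloroethynyl ether diyne F11, which is kept cold in solution.
 - Cp*RuCl(cod) with 21 at room temperature gives the 7-chloro-5-(diethoxymethyl)dihydrobenzofuran F12, chlorine being the directing substituent.
 - Miyaura borylation (Pd(OAc)2, XPhos, B2pin2, KOAc, dioxane, 100 °C) gives the 7-pinacolboryl compound F13.
 - NaBO3·4H2O gives the 7-hydroxy acetal F14, and PPTS in wet acetone cleaves the acetal to give 24.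

3. Step 7. The silyloxy group may be lost by β-elimination from the propargylic zinc tautomer, addition to the electron-rich aldehyde may be slower than protonolysis of the reagent, or the anti/syn discrimination may be weak.
 Fallback: an isolable allenylboronate replaces the zinc reagent made in the flask. The fallback sets out from 9 and comes back at 12.
 - Methyl chloroformate and pyridine give methyl (2R)-1-(triisopropylsilyloxy)-4-(trimethylsilyl)but-3-yn-2-yl carbonate F15.
 - Copper-catalysed anti-SN2' borylation (CuOt-Bu, Xantphos, B2pin2, THF) gives the (aS)-allenyl pinacol boronate F16, which has the same spatial arrangement as 11 and no propargylic metal tautomer that could eliminate.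
 - Warming F16 with 2 in toluene (closed six-membered transition state, as in an allylboration) and hydrolysis of the borate give 12.

**Further compounds**

F1 | step 11 | [3,5-dimethoxy-4-(triisopropylsilyloxy)phenyl]methanol | COc1cc(CO)cc(OC)c1O[Si](C(C)C)(C(C)C)C(C)C
F2 | step 11 | 3-bromo-4-{[3,5-dimethoxy-4-(triisopropylsilyloxy)phenyl]methoxy}-5-methoxybenzaldehyde | COc1cc(C=O)cc(Br)c1OCc1cc(OC)c(O[Si](C(C)C)(C(C)C)C(C)C)c(OC)c1
F3 | step 11 | dimethyl acetal of F2 | COc1cc(C(OC)OC)cc(Br)c1OCc1cc(OC)c(O[Si](C(C)C)(C(C)C)C(C)C)c(OC)c1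
F4 | step 11 | tert-butyl 2-[5-(dimethoxymethyl)-2-{[3,5-dimethoxy-4-(triisopropylsilyloxy)phenyl]methoxy}-3-methoxyphenyl]acetate | COc1cc(C(OC)OC)cc(CC(=O)OC(C)(C)C)c1OCc1cc(OC)c(O[Si](C(C)C)(C(C)C)C(C)C)c(OC)c1
F5 | step 11 | tert-butyl 2-diazo-2-[5-(dimethoxymethyl)-2-{[3,5-dimethoxy-4-(triisopropylsilyloxy)phenyl]methoxy}-3-methoxyphenyl]acetate | COc1cc(C(OC)OC)cc(C(=[N+]=[N-])C(=O)OC(C)(C)C)c1OCc1cc(OC)c(O[Si](C(C)C)(C(C)C)C(C)C)c(OC)c1
F6 | step 11 | tert-butyl cis-(2R,3S)-5-(dimethoxymethyl)-2-[3,5-dimethoxy-4-(triisopropylsilyloxy)phenyl]-7-methoxy-2,3-dihydro-1-benzofuran-3-carboxylate | COc1cc([C@@H]2Oc3c(OC)cc(C(OC)OC)cc3[C@@H]2C(=O)OC(C)(C)C)cc(OC)c1O[Si](C(C)C)(C(C)C)C(C)C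
F7 | step 11 | tert-butyl trans-(2R,3R)-5-(dimethoxymethyl)-2-[3,5-dimethoxy-4-(triisopropylsilyloxy)phenyl]-7-methoxy-2,3-dihydro-1-benzofuran-3-carboxylate | COc1cc([C@@H]2Oc3c(OC)cc(C(OC)OC)cc3[C@H]2C(=O)OC(C)(C)C)cc(OC)c1O[Si](C(C)C)(C(C)C)C(C)C
F8 | step 11 | [(2R,3S)-5-(dimethoxymethyl)-2-[3,5-dimethoxy-4-(triisopropylsilyloxy)phenyl]-7-methoxy-2,3-dihydro-1-benzofuran-3-yl]methanol | COc1cc([C@@H]2Oc3c(OC)cc(C(OC)OC)cc3[C@H]2CO)cc(OC)c1O[Si](C(C)C)(C(C)C)C(C)C
F9 | step 11 | (2R,3S)-5-(dimethoxymethyl)-2-[3,5-dimethoxy-4-(triisopropylsilyloxy)phenyl]-7-methoxy-3-[(triisopropylsilyloxy)methyl]-2,3-dihydro-1-benzofuran | COc1cc([C@@H]2Oc3c(OC)cc(C(OC)OC)cc3[C@H]2CO[Si](C(C)C)(C(C)C)C(C)C)cc(OC)c1O[Si](C(C)C)(C(C)C)C(C)C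
F10 | step 9 | (1R,2S)-1-aryl-1-{[(E)-1,2-dichloroethenyl]oxy}-2-[(triisopropylsilyloxy)methyl]but-3-yne (aryl = 3,5-dimethoxy-4-(triisopropylsilyloxy)phenyl) | COc1cc([C@@H]([C@H](CO[Si](C(C)C)(C(C)C)C(C)C)C#C)O/C(Cl)=C\Cl)cc(OC)c1O[Si](C(C)C)(C(C)C)C(C)C
F11 | step 9 | (1R,2S)-1-aryl-1-[(chloroethynyl)oxy]-2-[(triisopropylsilyloxy)methyl]but-3-yne (same aryl) | COc1cc([C@@H]([C@H](CO[Si](C(C)C)(C(C)C)C(C)C)C#C)OC#CCl)cc(OC)c1O[Si](C(C)C)(C(C)C)C(C)C
F12 | step 9 | (2R,3S)-7-chloro-5-(diethoxymethyl)-2-[3,5-dimethoxy-4-(triisopropylsilyloxy)phenyl]-3-[(triisopropylsilyloxy)methyl]-2,3-dihydro-1-benzofuran | COc1cc([C@@H]2Oc3c(Cl)cc(C(OCC)OCC)cc3[C@H]2CO[Si](C(C)C)(C(C)C)C(C)C)cc(OC)c1O[Si](C(C)C)(C(C)C)C(C)C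
F13 | step 9 | (2R,3S)-5-(diethoxymethyl)-2-[3,5-dimethoxy-4-(triisopropylsilyloxy)phenyl]-7-(4,4,5,5-tetramethyl-1,3,2-dioxaborolan-2-yl)-3-[(triisopropylsilyloxy)methyl]-2,3-dihydro-1-benzofuran | COc1cc([C@@H]2Oc3c(B4OC(C)(C)C(C)(C)O4)cc(C(OCC)OCC)cc3[C@H]2CO[Si](C(C)C)(C(C)C)C(C)C)cc(OC)c1O[Si](C(C)C)(C(C)C)C(C)C
F14 | step 9 | (2R,3S)-5-(diethoxymethyl)-2-[3,5-dimethoxy-4-(triisopropylsilyloxy)phenyl]-3-[(triisopropylsilyloxy)methyl]-2,3-dihydro-1-benzofuran-7-ol | COc1cc([C@@H]2Oc3c(O)cc(C(OCC)OCC)cc3[C@H]2CO[Si](C(C)C)(C(C)C)C(C)C)cc(OC)c1O[Si](C(C)C)(C(C)C)C(C)C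
F15 | step 7 | methyl (2R)-1-(triisopropylsilyloxy)-4-(trimethylsilyl)but-3-yn-2-yl carbonate | C[Si](C)(C)C#C[C@@H](OC(=O)OC)CO[Si](C(C)C)(C(C)C)C(C)C
F16 | step 7 | 2-[(aS)-4-(triisopropylsilyloxy)-1-(trimethylsilyl)buta-1,2-dien-1-yl]-4,4,5,5-tetramethyl-1,3,2-dioxaborolane | CC1(C)OB(OC1(C)C)C([Si](C)(C)C)=[C@]=C([H])CO[Si](C(C)C)(C(C)C)C(C)C
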